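**Assumption:** the target, (2,3,6-tribromo-4,5-dihydroxyphenyl)methanol, has no stereocentre, so "single enantiomer" means the one achiral compound. The only stereocentre in the route (racemic acid 3) is destroyed in step 2.

**Retrosynthetic overview**
1. Target 9 comes from aldehyde 8 by hydride reduction (FGI at the benzylic carbon).
2. The two bromines ortho to CHO in 8 are disconnected to give 7, the ring being activated by the free catechol; 7 comes from 5-bromovanillin 6 by O-demethylation, and 6 from vanillin 5.
3. The aldehyde carbon of 5 is traced to mandelic acid 3 by oxidative decarboxylation.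
4. Key C–C disconnection: the aryl–C(OH) bond of 3, made by aldol-type addition of guaiacol phenolate 1 (a vinylogous enolate) to the aldehyde of glyoxylic acid 2.
5. No ring is formed; the benzene ring is bought with guaiacol.

**Route**

Step 1
Reactants: 1 guaiacol (2-methoxyphenol); 2 glyoxylic acid (50 % aqueous solution)
Product: 3 (±)-4-hydroxy-3-methoxymandelic acid
Conditions: NaOH (2.2 equiv), H2O, 1 in 1.5-fold excess, 0–5 °C → rt, 24 h; then HCl to pH 1–2, toluene wash (recovers 1), EtOAc extraction, crystallisation
Reagents that add atoms: none
Why: the sodium phenolate of 1 reacts as a vinylogous enolate through its para carbon with the aldehyde carbonyl of glyoxylate (intermolecular aldol-type hydroxyalkylation), para attack being favoured in the cold with excess phenol; the new carbinol centre forms racemic and is removed in step 2.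

Step 2
Reactants: 3 (±)-4-hydroxy-3-methoxymandelic acid
Product: 5 vanillin, via arylglyoxylic acid 4 (not isolated)
Conditions: air (O2), CuSO4 (5 mol %), aq NaOH, 90 °C; then HCl to pH 2, 70 °C
Reagents that add atoms: none
Why: Cu(II)/O2 dehydrogenates the electron-rich p-hydroxymandelate to the α-keto acid 4, which loses CO2 on acidification and warming (oxidative decarboxylation), leaving the aldehyde.

Step 3
Reactants: 5 vanillin
Product: 6 5-bromovanillin (3-bromo-4-hydroxy-5-methoxybenzaldehyde)
Conditions: Br2 (1.05 equiv), AcOH, 15 °C → rt, 2 h; pour into water, filter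
Reagents that add atoms: bromine, BrBr
Why: electrophilic aromatic bromination goes to the only free position ortho to the phenolic OH (para is blocked by CHO), and the deactivated product resists a second bromination under these conditions.

Step 4
Reactants: 6 5-bromovanillin
Product: 7 3-bromo-4,5-dihydroxybenzaldehyde
Conditions: BBr3 (2.5 equiv), CH2Cl2, −78 °C → rt; then ice/H2O, EtOAc extraction
Reagents that add atoms: none
Why: Lewis acid ether cleavage, in which boron binds the methoxy oxygen and bromide removes the methyl group by SN2; the aryl bromide and aldehyde survive, and water hydrolyses the aryl borate to the catechol.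

Step 5
Reactants: 7 3-bromo-4,5-dihydroxybenzaldehyde
Product: 8 2,3,6-tribromo-4,5-dihydroxybenzaldehyde
Conditions: Br2 (2.5 equiv), Fe powder (5 mol %), AcOH, 70 °C; then aq NaHSO3, filter, recrystallise
Reagents that add atoms: bromine, BrBr
Why: electrophilic aromatic bromination; the two remaining ring positions are ortho and para to the C5 hydroxyl, so excess Br2 with FeBr3 formed in situ fills both, while the CHO and Br substituents hold back oxidation of the catechol to a quinone.

Step 6
Reactants: 8 2,3,6-tribromo-4,5-dihydroxybenzaldehyde
Product: 9 (2,3,6-tribromo-4,5-dihydroxyphenyl)methanol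
Conditions: NaBH4 (2 equiv), THF/H2O 4:1, 0 °C → rt; then dil. HCl to pH 5 at 0 °C, EtOAc extraction (no MeOH, no strong acid)
Reagents that add atoms: none
Why: borohydride reduction of the aldehyde (hydride addition) leaves aryl bromides and phenols untouched, and the cold, weakly acidic, methanol-free work-up avoids quinone-methide etherification of the p-hydroxybenzyl alcohol.

**Compound list**
1 | guaiacol (2-methoxyphenol) | COc1ccccc1O | starting material
2 | glyoxylic acid | O=CC(=O)O | starting material
3 | (±)-4-hydroxy-3-methoxymandelic acid (racemic 2-hydroxy-2-(4-hydroxy-3-methoxyphenyl)acetic acid) | COc1cc(C(O)C(=O)O)ccc1O | intermediate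
4 | (4-hydroxy-3-methoxyphenyl)glyoxylic acid (not isolated) | COc1cc(C(=O)C(=O)O)ccc1O | intermediate
5 | vanillin (4-hydroxy-3-methoxybenzaldehyde) | COc1cc(C=O)ccc1O | intermediate
6 | 5-bromovanillin (3-bromo-4-hydroxy-5-methoxybenzaldehyde) | COc1cc(C=O)cc(Br)c1O | intermediate
7 | 3-bromo-4,5-dihydroxybenzaldehyde | O=Cc1cc(O)c(O)c(Br)c1 | intermediate
8 | 2,3,6-tribromo-4,5-dihydroxybenzaldehyde | O=Cc1c(Br)c(O)c(O)c(Br)c1Br | intermediate
9 | (2,3,6-tribromo-4,5-dihydroxyphenyl)methanol | OCc1c(Br)c(O)c(O)c(Br)c1Br | target

**Total step count:** 6
**Longest linear sequence:** 6 steps (1 → 3 → 5 → 6 → 7 → 8 → 9)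

**Steps most likely to fail, with fallbacks**

Step 1 (some ortho attack and bis-hydroxyalkylation; the product is water-soluble and hard to isolate). The fallback sets out from 2 and replaces 1 by the ortho-blocked phenol 2-bromo-6-methoxyphenol F1 (commercial), so that only the para carbon can react. The same NaOH-mediated hydroxyalkylation gives (±)-3-bromo-4-hydroxy-5-methoxymandelic acid F2. Cu(II)/air oxidation in aqueous NaOH then passes through 2-(3-bromo-4-hydroxy-5-methoxyphenyl)-2-oxoacetic acid F3 (not isolated), which decarboxylates on acidification. The fallback comes back to the route at 6, so the bromine is carried in from the start and steps 2 and 3 fall away.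

Step 2 (over-oxidation to vanillic acid or phenolic coupling under hot alkaline aerobic conditions). The fallback sets out from 3 and replaces the oxidative decarboxylation by a reduction and glycol cleavage. BH3·THF (THF, 0 °C → rt) reduces the carboxylic acid to (±)-1-(4-hydroxy-3-methoxyphenyl)ethane-1,2-diol F4. NaIO4 (1.0 equiv, THF/H2O, pH 7, 0 °C) then cleaves the 1,2-diol. The fallback comes back to the route at 5.

Step 5 (incomplete bromination at the hindered positions flanking CHO, ipso-bromodeformylation, or oxidation of the free catechol). The fallback sets out from 6 and carries the catechol as its oxidation-proof dimethyl ether, which tolerates a much stronger brominating system. MeI/K2CO3 in DMF gives 3-bromo-4,5-dimethoxybenzaldehyde F5. Excess NBS in conc. H2SO4 (rt → 50 °C) brominates both open positions to give 2,3,6-tribromo-4,5-dimethoxybenzaldehyde F6. BBr3 (CH2Cl2, −78 °C → rt) then removes both methyl groups. The fallback comes back to the route at 8 and replaces steps 4 and 5.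

**Further compounds**
F1 | step 1 | 2-bromo-6-methoxyphenol | COc1cccc(Br)c1O
F2 | step 1 | (±)-3-bromo-4-hydroxy-5-methoxymandelic acid | COc1cc(C(O)C(=O)O)cc(Br)c1O
F3 | step 1 | 2-(3-bromo-4-hydroxy-5-methoxyphenyl)-2-oxoacetic acid | COc1cc(C(=O)C(=O)O)cc(Br)c1O
F4 | step 2 | (±)-1-(4-hydroxy-3-methoxyphenyl)ethane-1,2-diol | COc1cc(C(O)CO)ccc1O
F5 | step 5 | 3-bromo-4,5-dimethoxybenzaldehyde | COc1cc(C=O)cc(Br)c1OC
F6 | step 5 | 2,3,6-tribromo-4,5-dimethoxybenzaldehyde | COc1c(OC)c(Br)c(Br)c(C=O)c1Br
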